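(The earlier runs and the new flask were generated by integration on assumed constants.)

A small charge of starting material met a larger charge of coupling partner in ochre, 0.015 M against 0.0486 M, so starting material was the limiting reagent there and I kept my books on it.

| flask | starting material | coupling partner | precatalyst | temperature | remark | time |
|---|---|---|---|---|---|---|
| maple | 0.054 M | 0.0486 M | 3.7 mM | 30 °C | run made earlier |  |
| elm | 0.054 M | 0.0486 M | 6.7 mM | 62 °C | run made earlier |  |
| cedar | 0.035 M | 0.0486 M | 2.5 mM | 30 °C | run made earlier |  |
| teal | 0.054 M | 0.0486 M | 2.5 mM | 50 °C |  | 3.0 d |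
| violet | 0.054 M | 0.0300 M | 5.0 mM | 70 °C |  | 3.0 d |
| ochre | 0.015 M | 0.0486 M | 2.5 mM | 90 °C |  | 3.0 d |
| grey | 0.054 M | 0.200 M | 2.5 mM | 35 °C |  | 3.0 d |
| red | 0.054 M | 0.0250 M | 4.0 mM | 65 °C |  | 3.0 d |

maple run (percent of the starting material charged)

| time / d | target / % |
|---|---|
| 0.208 | 0 |
| 0.625 | 0 |
| 1.04 | 0 |
| 1.67 | 0.8 |
| 2.50 | 0 |
| 3.00 | 0.1 |
| 5.00 | 0.3 |

elm run (percent of the starting material charged)

| time / h | target / % |
|---|---|
| 3.00 | 0.8 |
| 6.00 | 2.9 |
| 8.00 | 4.7 |
| 12.0 | 9.2 |
| 15.0 | 13.9 |
| 20.0 | 21.0 |

cedar run (percent of the starting material charged)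

| time / d | target / % |
|---|---|
| 0.833 | 0.2 |
| 1.67 | 0.6 |
| 2.50 | 0 |
| 3.00 | 0 |
| 5.00 | 0.2 |

(each reading ± 0.3 percentage points)

- percent here means starting material units held: one spent catalyst counts as two
- on the list of suspects stand: catalyst intermediate C -> free catalyst + target; precatalyst -> free catalyst; starting material + catalyst intermediate C -> spent catalyst; catalyst intermediate B -> catalyst intermediate C; coupling partner + free catalyst <-> catalyst intermediate A; starting material + catalyst intermediate A <-> catalyst intermediate B

* all flasks from highest to lowest amount of target, in percent of the starting material charged, at 3.0 d (teal / violet / ochre / grey / red)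
* the amount of target, in percent of the starting material charged of the flask you put first, at 3.0 d
* the amount of target, in percent of the starting material charged of the flask you put last, at 3.0 d

Every mole of ochre's starting material had to stand in one of a few entries: left over, in target, or on the catalyst. Intermediates B and C hold one unit and spent catalyst holds two, so I reckoned one share from the charges:

claim = two × precatalyst charged / starting material charged = 33.3%

I named this the catalyst's claim, the share of the charged starting material that the whole catalyst charge holds once it is spent.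

Next came the entry for what was left over. Ochre needed an average turnover of

starting material / (precatalyst × time) = 0.0833 h⁻¹

Elm, with its 21.0% after 20.0 h, had already averaged 0.0846 h⁻¹ per catalyst charged, about the same, and at 62 °C, cooler than ochre's 90 °C. I therefore booked the leftover entry near zero, which placed ochre's target between 66.7% and the full charge. I went no tighter, since the runs read target and not spent catalyst.

The forecast gave ochre > violet > red > teal > grey, with 88% first and 0.5% last, holding that “Low starting material favours turnover over deactivation”.

The flask gave ochre > violet > red > teal > grey, with ochre at 99.6% and grey at 0.414%.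

    catalyst intermediate C → free catalyst + target (k = 1.14 h⁻¹, Ea = 98.0 kJ mol⁻¹)
    precatalyst → free catalyst (k = 0.00920 h⁻¹, Ea = 101 kJ mol⁻¹)
    starting material + catalyst intermediate C → spent catalyst (k = 1.22 M⁻¹ h⁻¹, Ea = 61.0 kJ mol⁻¹)
    catalyst intermediate B → catalyst intermediate C (k = 0.704 h⁻¹, Ea = 108 kJ mol⁻¹)
    coupling partner + free catalyst ⇌ catalyst intermediate A (K = 35.0 M⁻¹, k = 28.8 M⁻¹ h⁻¹, Ea = 65.0 kJ mol⁻¹, ΔH = −33.0 kJ mol⁻¹)
    starting material + catalyst intermediate A ⇌ catalyst intermediate B (K = 13.0 M⁻¹, k = 32.0 M⁻¹ h⁻¹, Ea = 58.0 kJ mol⁻¹, ΔH = −8.00 kJ mol⁻¹)
    (constants at 50 °C)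

Ochre's spent catalyst stood at 1.05% of the catalyst charged, and its intermediates B and C at 0% and 0%, so the books closed thus:

target 99.6% + left 0.016% + spent 0.350% = >99.9%

With the charges as they stood in ochre, starting material took intermediate A with a half-life of 0.13 h, forward step alone. It took intermediate C to spent catalyst with a half-life of 0.13 d, 23.2 times longer.

In the flask like grey kept at 60 °C, the claim shrinks to 9.26%, so with 44% left, target had to reach at least 46.7%. The computed flask held 52.9%, with 31.2% of its catalyst spent, which drew 2.89% of the charge.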